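23 is traced back to hydroazulenone 17 by end-game steps only: C4-OH-directed reduction of C6=O, conversion of the C14 ester to the enal, and aroylation of the secondary C6-OH.
Key disconnection: the ring-fusion bond C1–C5 of 17 comes from a C1–C6 bond in the cis-decalin triol monomesylate 15. One 1,2-shift contracts the six-membered ring C1–C2–C3–C4–C5–C6 to the cyclopentane C1–C5 and expands the cyclohexene C1/C6–C10 to the cycloheptene.
Enabling feature: the cyclopentane plus exocyclic C6 is a hidden p-menthane (carvone) ring. O4 and O6 stand 1,3 (aldol pattern) across the ring-fusion methine C5, and C5 is bonded to quaternary C1. This is the product pattern of a semipinacol shift of C1 from a C6 carbinol to a C5 leaving group.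
15 comes from the cis-hydroxy diene ester 13 (syn-dihydroxylation). 13 comes from the linear dienone 6 (β-face nucleophilic epoxidation, reductive opening, enol triflate carbonylation). 6 comes from Robinson annulation of (+)-dihydrocarvone 1 with methyl vinyl ketone 2.
Ring order: ring A is bought with 1, ring B is made in step 1, and both rings are resized together in step 10. The stereochemical relay runs C4 (carvone) → C1 → C6 → C4/C5 → C5 (inverted) → C6.

Key step: step 10

Remark: atoms carry the daucane numbers of the target in all intermediates (C1 quaternary CH3-bearing fusion carbon, C4 carbinol carbon, C5 fusion CH, C6 ester-bearing CH, C8 formyl-bearing sp2 carbon, C14 formyl carbon; ring A = C1–C6, ring B = C1/C6–C10; β = face of the C1 methyl). Commercial 1 is taken as the (5R) mixture of C2 epimers, whose labile centre is erased by enolisation in step 1.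

Step 1
Reactants: 1 (+)-dihydrocarvone; 2 methyl vinyl ketone
Product: 4 cis-fused ketol (1β-CH3/6β-OH/4α-isopropenyl/C8 ketone), via Michael adduct diketone 3 (not isolated)
Conditions: KOH (0.1 equiv), EtOH–Et2O, −10 to 0 °C; recrystallisation
Reagents that add atoms: none
Why: Robinson-type Michael addition/intramolecular aldol, in which the more substituted enolate of 1 should be alkylated axially on the face cis to the equatorial isopropenyl group (the usual outcome for dihydrocarvone), setting C1 as R, the aldol closes ring B to the cis-ketol, and crystallisation should remove the minor C1 epimer.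

Step 2
Reactants: 4 cis-fused ketol
Product: 6 linear dienone, via isopropenyl enone 5 (not isolated)
Conditions: p-TsOH·H2O (0.2 equiv), toluene, reflux, Dean–Stark
Reagents that add atoms: none
Why: Acid-catalysed dehydration (last stage of the Robinson annulation) followed by acid-catalysed double-bond migration through the tertiary cation and the extended dienol should move the isopropenyl C=C into conjugation (C4=C5–C6=C7–C8=O), erasing C4 and C6 on purpose while quaternary C1 cannot epimerise.

Step 3
Reactants: 6 linear dienone
Product: 7 6β,7β-epoxy ketone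
Conditions: 30% H2O2, NaOH (0.3 equiv), MeOH, 0 °C
Reagents that add atoms: hydrogen peroxide, OO
Why: Weitz–Scheffer nucleophilic epoxidation, in which hydroperoxide should add 1,4 to C6 (as with steroidal 4,6-dien-3-ones) and axially on the β face (as with 4-en-3-ones and 10-methyloctalones), placing O6 cis to the C1 methyl and leaving the electron-rich C4=C5 bond untouched.

Step 4
Reactants: 7 6β,7β-epoxy ketone
Product: 8 6β-hydroxy ketone (tertiary allylic ketol with C4=C5)
Conditions: SmI2 (2.2 equiv), THF–MeOH, −90 °C
Reagents that add atoms: none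
Why: SmI2 reduction of an α,β-epoxy ketone cleaves only the Cα–O bond (C7–O) via the ketyl, so the C6–O bond and its β configuration are kept, and the cold near-neutral medium should avoid dehydration back to 6.

Step 5
Reactants: 8 6β-hydroxy ketone
Product: 9 6β-trimethylsilyl ether
Conditions: N-(trimethylsilyl)imidazole, CH2Cl2, 0 to 23 °C
Reagents that add atoms: N-(trimethylsilyl)imidazole, C[Si](C)(C)n1ccnc1
Why: Non-acidic, weakly basic O-silylation masks the tertiary allylic alcohol so that no alkoxide is present to trigger retro-aldol cleavage in the next step.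

Step 6
Reactants: 9 6β-trimethylsilyl ether
Product: 11 C8 enol triflate (C8=C9), via potassium enolate 10 (not isolated)
Conditions: KHMDS, THF, −78 °C; then Comins' reagent, −78 °C
Reagents that add atoms: Comins' reagent, FC(F)(F)S(=O)(=O)N(c1ccc(Cl)cn1)S(=O)(=O)C(F)(F)F
Why: Kinetic enolisation/O-triflation, in which the bulky base should take a proton from unhindered C9 rather than from C7 (neopentyl-like, next to the fully substituted C6), fixing the double bond at C8=C9 and avoiding β-elimination of the silyloxy group.

Step 7
Reactants: 11 C8 enol triflate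
Product: 13 cis-hydroxy diene ester (methyl ester C14 on C8), via silyl-protected methyl ester 12 (not isolated)
Conditions: Pd(OAc)2 (5 mol %), PPh3, CO (1 atm), Et3N, MeOH–DMF, 40 °C; then K2CO3 (cat.), MeOH, 0 °C
Reagents that add atoms: carbon monoxide, [C-]#[O+]; methanol, CO
Why: Pd(0)-catalysed alkoxycarbonylation of an enol triflate installs C14 at the ester level with the C8=C9 bond in place, and mild methanolysis then frees the 6β-OH, which is no longer a β-hydroxy ketone and so is stable.

Step 8
Reactants: 13 cis-hydroxy diene ester
Product: 14 all-cis triol ester (4β,5β,6β-triol/4α-isopropyl)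
Conditions: OsO4 (5 mol %), Me3NO·2H2O (1.5 equiv), CH2Cl2, 23 °C
Reagents that add atoms: trimethylamine N-oxide, C[N+](C)(C)[O-]; water, O
Why: Hydroxyl-directed catalytic osmylation (Upjohn-type) should attack the electron-rich C4=C5 bond rather than the enoate, from the β face, which is the convex face of the cis-decalin, is anti to C7 and is hydrogen-bond directed by the 6β-OH, thereby setting C4 (final) and C5 (to be inverted).

Step 9
Reactants: 14 all-cis triol ester
Product: 15 5β-mesylate
Conditions: MsCl (1.2 equiv), Et3N, CH2Cl2, −20 °C
Reagents that add atoms: methanesulfonyl chloride, CS(=O)(=O)Cl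
Why: Selective sulfonylation, since only the secondary C5-OH can react while the two flanking tertiary alcohols are inert, and all three oxygens being cis rules out epoxide closure.

Step 10
Reactants: 15 5β-mesylate
Product: 17 trans-fused hydroazulenone (4β-OH/5α-H/C6 ketone), via bis(diethylaluminium) alkoxide 16 (not isolated)
Conditions: Et3Al (4 equiv), CH2Cl2, −78 to 0 °C; cold aq. Rochelle salt
Reagents that add atoms: none
Why: Et3Al first converts both tertiary alcohols into aluminium alkoxides (16) and a further equivalent activates the mesylate, so the O6 lone pair pushes the antiperiplanar ring-fusion bond C1–C6 onto C5 as mesylate leaves; this is a push–pull semipinacol, the organoaluminium-promoted pinacol-type rearrangement of a vic-diol monosulfonate, and the same reaction type is known to convert 9-hydroxy-1-sulfonyloxydecalins into hydroazulenones. The new C1–C5 bond closes the cyclopentane C1–C2–C3–C4–C5 by contraction of ring A (backside, SN2-like 1,2-shift across C5–C6) and at the same time closes the cycloheptene C1/C5/C6/C7/C8/C9/C10 by inserting C5 into the former cyclohexene. C5 is the only stereocentre made: it is inverted because C1 must arrive anti to the 5β-mesylate, C1 migrates with retention, and together this fixes 5α-H and the trans ring fusion, while C4 is untouched and C6 becomes a ketone exactly where the ester oxygen is needed. The geometry is secured by the cis-decalin: with isopropyl equatorial the mesylate is equatorial on ring A and is therefore antiperiplanar only to ring bonds (C6–C1 and C4–C3), not to C6–C7. Of these two bonds C6–C1 should migrate, because C1 is a tertiary-alkyl migrating group against primary-alkyl C3 and because its shift relieves the congested bond between two fully substituted carbons. The product leaves the flask as a chelated aluminium aldolate, which should hold back retro-aldol cleavage, β-elimination and drift of the C8=C9 bond until the cold quench.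

Step 11
Reactants: 17 trans-fused hydroazulenone
Product: 18 4β,6α-diol ester
Conditions: Me4NBH(OAc)3 (5 equiv), MeCN–AcOH, −20 °C
Reagents that add atoms: none
Why: Evans–Saksena reduction, in which the 4β-OH binds boron and delivers hydride intramolecularly through a chair-like six-membered transition state to the otherwise shielded β face of C6, giving the equatorial 6α-alcohol, while the enoate is inert to this reagent.

Step 12
Reactants: 18 4β,6α-diol ester
Product: 19 4β,6α,14-triol
Conditions: DIBAL-H (5 equiv), CH2Cl2, −78 °C; Rochelle salt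
Reagents that add atoms: none
Why: DIBAL-H 1,2-reduction of the α,β-unsaturated methyl ester gives the primary allylic alcohol without touching the trisubstituted alkene or any stereocentre.

Step 13
Reactants: 19 4β,6α,14-triol
Product: 20 4β,6α-dihydroxy enal
Conditions: activated MnO2, CH2Cl2, 23 °C
Reagents that add atoms: none
Why: MnO2 oxidises only the allylic primary alcohol, leaving the saturated secondary C6-OH and the tertiary C4-OH unchanged.

Step 14
Reactants: 20 4β,6α-dihydroxy enal; 21 4-acetoxybenzoic acid
Product: 22 6α-(4-acetoxybenzoate)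
Conditions: DCC, DMAP (cat.), CH2Cl2, 23 °C
Reagents that add atoms: none
Why: Steglich esterification acylates the only accessible hydroxyl (secondary, equatorial C6-OH) with retention, the tertiary C4-OH next to isopropyl being too hindered, and the enal tolerates these conditions.

Step 15
Reactants: 22 6α-(4-acetoxybenzoate)
Product: 23 target
Conditions: K2CO3 (0.2 equiv), MeOH, 0 °C; pH 7 buffer
Reagents that add atoms: none
Why: Base-catalysed transesterification removes the activated phenolic acetate much faster than it can attack the hindered secondary alkyl benzoate, and C7-H is not vinylogously acidic, so no β-elimination pathway is open.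

Compound list
1 | (+)-dihydrocarvone, (5R)-2-methyl-5-(prop-1-en-2-yl)cyclohexan-1-one, mixture of C2 epimers | CC1CC[C@@H](C(C)=C)CC1=O | starting material
2 | methyl vinyl ketone (but-3-en-2-one) | CC(=O)C=C | starting material
3 | Michael adduct diketone, (2R,5R)-2-methyl-2-(3-oxobutyl)-5-(prop-1-en-2-yl)cyclohexan-1-one (oxobutyl chain cis to isopropenyl) | CC(=O)CC[C@@]1(C)CC[C@@H](C(C)=C)CC1=O | intermediate
4 | cis-fused decalin ketol: 1β-CH3, 6β-OH, 4α-isopropenyl, C8 ketone | C[C@]12CC[C@@H](C(C)=C)C[C@@]1(O)CC(=O)CC2 | intermediate
5 | isopropenyl enone: C6=C7–C8=O, 1β-CH3, 4α-isopropenyl | C[C@]12CC[C@@H](C(C)=C)CC1=CC(=O)CC2 | intermediate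
6 | linear dienone, (4aR)-4a-methyl-7-(propan-2-yl)-4,4a,5,6-tetrahydronaphthalen-2(3H)-one | C[C@]12CCC(C(C)C)=CC1=CC(=O)CC2 | intermediate
7 | 6β,7β-epoxy ketone (epoxide cis to the C1 methyl, C4=C5 retained) | C[C@]12CCC(C(C)C)=C[C@]13O[C@@H]3C(=O)CC2 | intermediate
8 | 6β-hydroxy ketone: cis-fused, tertiary allylic OH at C6, C4=C5 bearing isopropyl, C8 ketone | C[C@]12CCC(C(C)C)=C[C@@]1(O)CC(=O)CC2 | intermediate
9 | 6β-trimethylsilyl ether of 8 | C[C@]12CCC(C(C)C)=C[C@@]1(O[Si](C)(C)C)CC(=O)CC2 | intermediate
10 | potassium C8/C9 enolate of 9 | [K+].C[C@]12CCC(C(C)C)=C[C@@]1(O[Si](C)(C)C)CC([O-])=CC2 | intermediate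
11 | C8 enol triflate (C8=C9) of 9 | C[C@]12CCC(C(C)C)=C[C@@]1(O[Si](C)(C)C)CC(OS(=O)(=O)C(F)(F)F)=CC2 | intermediate
12 | silyl-protected methyl ester (CO2Me on C8, C8=C9, 6β-OTMS) | C[C@]12CCC(C(C)C)=C[C@@]1(O[Si](C)(C)C)CC(C(=O)OC)=CC2 | intermediate
13 | cis-hydroxy diene ester (6β-OH, 1β-CH3, C4=C5 isopropyl alkene, C8=C9 enoate) | C[C@]12CCC(C(C)C)=C[C@@]1(O)CC(C(=O)OC)=CC2 | intermediate
14 | all-cis triol ester (4β-OH, 4α-isopropyl, 5β-OH, 6β-OH, 1β-CH3, cis-decalin) | C[C@]12CC[C@@](O)(C(C)C)[C@H](O)[C@@]1(O)CC(C(=O)OC)=CC2 | intermediate
15 | 5β-mesylate of 14 | C[C@]12CC[C@@](O)(C(C)C)[C@H](OS(C)(=O)=O)[C@@]1(O)CC(C(=O)OC)=CC2 | intermediate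
16 | bis(diethylaluminium) 4,6-dialkoxide of 15 | C[C@]12CC[C@@](O[Al](CC)CC)(C(C)C)[C@H](OS(C)(=O)=O)[C@@]1(O[Al](CC)CC)CC(C(=O)OC)=CC2 | intermediate
17 | trans-fused hydroazulenone (4β-OH, 4α-isopropyl, 5α-H, 1β-CH3, C6 ketone, C8=C9 methyl enoate) | CC(C)[C@]1(O)CC[C@]2(C)CC=C(C(=O)OC)CC(=O)[C@H]21 | intermediate
18 | 4β,6α-diol methyl ester | CC(C)[C@]1(O)CC[C@]2(C)CC=C(C(=O)OC)C[C@H](O)[C@H]21 | intermediate
19 | 4β,6α,14-triol | CC(C)[C@]1(O)CC[C@]2(C)CC=C(CO)C[C@H](O)[C@H]21 | intermediate
20 | 4β,6α-dihydroxy enal | CC(C)[C@]1(O)CC[C@]2(C)CC=C(C=O)C[C@H](O)[C@H]21 | intermediate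
21 | 4-acetoxybenzoic acid | CC(=O)Oc1ccc(cc1)C(=O)O | starting material
22 | 6α-(4-acetoxybenzoate) of 20 | CC(C)[C@]1(O)CC[C@]2(C)CC=C(C=O)C[C@H](OC(=O)c3ccc(OC(C)=O)cc3)[C@H]21 | intermediate
23 | target, 4β-hydroxy-6α-(4-hydroxybenzoyloxy)dauc-8-en-14-al | CC(C)[C@]1(O)CC[C@]2(C)CC=C(C=O)C[C@H](OC(=O)c3ccc(O)cc3)[C@H]21 | target

Total step count: 15. Longest linear sequence: 15 steps (from 1).

Steps most likely to fail

Step 10. The O4 alkoxide may trigger migration of the other aligned ring bond (C4–C3). The aldol product may also suffer retro-aldol cleavage, or its C8=C9 bond may drift into conjugation with the ketone. The fallback sets out from 13 and comes back at 17. Hydroxyl-directed epoxidation (VO(acac)2, t-BuOOH, CH2Cl2) should give the 4β,5β-epoxy-6β-ol ester F1. In F1, O4 is itself part of the leaving group and so cannot push. A chelating Lewis acid (SnCl4 or Ti(Oi-Pr)Cl3, CH2Cl2, −78 °C) should then promote the 2,3-epoxy alcohol to β-hydroxy ketone semipinacol rearrangement, with the same anti shift of C1 to C5. This releases the 4β-OH directly.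

Step 3. Hydroperoxide may add at the δ-carbon (1,6-addition) or from the α face, giving poor site or facial selectivity. The fallback sets out from 6 and comes back at 8, bypassing 7. Copper(I)-catalysed conjugate borylation (B2pin2, CuCl, NaOt-Bu, bisphosphine, MeOH, THF) should deliver boron axially to C6 on the β face, as cuprates do with 10-methyloctalones, giving the 6β-(pinacolboryl) ketone F2. Stereoretentive oxidation (NaBO3·4H2O, THF–H2O) then gives 8.

Step 8. Turnover on the hindered C4=C5 bond may be slow, and oxidation of the enoate alkene may compete. The fallback sets out from 8 and comes back at 14. Dihydroxylation is moved forward to 8, where C4=C5 is the only C=C bond. The same OH-directed osmylation should give the triol ketone F3. Exhaustive silylation (TMSOTf, 2,6-lutidine) gives the tris(trimethylsilyl) ether F4. Kinetic enolisation and triflation (KHMDS, Comins' reagent) gives the enol triflate F5. Pd-catalysed methoxycarbonylation gives the silylated ester F6. K2CO3 in MeOH then removes the three silyl groups to give 14.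

Further compounds
F1 | step 10 | 4β,5β-epoxy-6β-ol ester | C[C@]12CC[C@]3(C(C)C)O[C@@H]3[C@@]1(O)CC(C(=O)OC)=CC2
F2 | step 3 | 6β-(pinacolboryl) ketone | C[C@]12CCC(C(C)C)=C[C@@]1(B3OC(C)(C)C(C)(C)O3)CC(=O)CC2
F3 | step 8 | 4β,5β,6β-triol ketone | C[C@]12CC[C@@](O)(C(C)C)[C@H](O)[C@@]1(O)CC(=O)CC2
F4 | step 8 | tris(trimethylsilyl) ether of F3 | C[C@]12CC[C@@](O[Si](C)(C)C)(C(C)C)[C@H](O[Si](C)(C)C)[C@@]1(O[Si](C)(C)C)CC(=O)CC2
F5 | step 8 | C8 enol triflate of F4 | C[C@]12CC[C@@](O[Si](C)(C)C)(C(C)C)[C@H](O[Si](C)(C)C)[C@@]1(O[Si](C)(C)C)CC(OS(=O)(=O)C(F)(F)F)=CC2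
F6 | step 8 | tris(trimethylsilyl) ether of 14 | C[C@]12CC[C@@](O[Si](C)(C)C)(C(C)C)[C@H](O[Si](C)(C)C)[C@@]1(O[Si](C)(C)C)CC(C(=O)OC)=CC2
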